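**Retrosynthetic overview**
1. The pyran ring is closed last: the C1 hydroxyl adds 6-endo to an ynenone, whose C4a–C4 bond comes from Sonogashira coupling of β-chloroenone 16 with dienyne 5.
2. The C8a quaternary centre, its acetyl group and the C8 carbinol come from one stereospecific 1,2-shift (semipinacol) of epoxy alcohol 15.
3. The oxirane of 15 is delivered by the C7 hydroxyl of o-quinol 14; C7 itself is set by enantioselective hydroxylative dearomatisation of phenol 13.
4. Phenol 13 comes from 3-chlorophenol (ortho-methyl via formylation/reduction, two halogenations, aryllithium addition to a silyloxyacetone); the benzene ring becomes the carbocycle.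
5. Dienyne 5 comes from (S)-2-methylbutan-1-ol by oxidation/Wittig and Horner–Wadsworth–Emmons olefination.

Assumption: 11 is bought as the silyl ether, and its silyl protecting group is not counted in the starting-material size (hydroxyacetone core, five non-hydrogen atoms).

**Step 1**
Reactants: 1 (S)-2-methylbutan-1-ol
Product: 3 (2E,4S)-2,4-dimethylhex-2-enal, via (S)-2-methylbutanal 2 (not isolated)
Conditions: TEMPO (10 mol%), PhI(OAc)2, CH2Cl2, rt; then Ph3P=C(Me)CHO, 40 °C
Reagents that add atoms: 2-(triphenylphosphoranylidene)propanal, CC(C=O)=P(c1ccccc1)(c1ccccc1)c1ccccc1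
Why: Tandem TEMPO oxidation–Wittig olefination: the aldehyde is made without epimerising its α-centre and is trapped in the same flask by the stabilised ylide, which gives the E-trisubstituted enal; the S centre comes unchanged from 1.

**Step 2**
Reactants: 3 (2E,4S)-2,4-dimethylhex-2-enal
Product: 5 (3E,5E,7S)-5,7-dimethylnona-3,5-dien-1-yne, via C-silyl dienyne 4 (not isolated)
Conditions: (EtO)2P(O)CH2C≡CSiMe3, LiHMDS, THF, −78 → 0 °C; then K2CO3 (cat.), MeOH, rt
Reagents that add atoms: diethyl [3-(trimethylsilyl)prop-2-yn-1-yl]phosphonate, CCOP(=O)(OCC)CC#C[Si](C)(C)C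
Why: Horner–Wadsworth–Emmons olefination with the lithiated propargylic phosphonate forms the new disubstituted alkene E-selectively (minor Z isomer removed on AgNO3-silica), and methanolysis removes the C-silyl group; no stereocentre is touched.

**Step 3**
Reactants: 6 3-chlorophenol
Product: 7 4-chloro-2-hydroxybenzaldehyde
Conditions: MgCl2, Et3N, (CH2O)n, MeCN, reflux
Reagents that add atoms: paraformaldehyde (formaldehyde), C=O
Why: Magnesium-phenoxide-directed ortho-formylation (Casnati–Skattebøl type) reacts only ortho to OH and at the less hindered ortho position, para to chlorine.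

**Step 4**
Reactants: 7 4-chloro-2-hydroxybenzaldehyde
Product: 8 5-chloro-2-methylphenol
Conditions: Et3SiH (2.5 equiv), TFA, CH2Cl2, rt → 40 °C
Reagents that add atoms: none
Why: Ionic hydrogenation: the ortho-hydroxybenzylic cation (o-quinone methide) formed in TFA is reduced by the silane down to the methyl group, and the aryl chloride is inert.

**Step 5**
Reactants: 8 5-chloro-2-methylphenol
Product: 10 4-bromo-2,3-dichloro-6-methylphenol, via 4-bromo-5-chloro-2-methylphenol 9 (not isolated)
Conditions: NBS, MeCN, 0 °C; then NCS, TsOH (cat.), 50 °C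
Reagents that add atoms: N-bromosuccinimide, O=C1CCC(=O)N1Br; N-chlorosuccinimide, O=C1CCC(=O)N1Cl
Why: Sequential electrophilic aromatic halogenation: NBS brominates para to OH, and the only activated position left (ortho to OH) is then chlorinated in the same pot.

**Step 6**
Reactants: 10 4-bromo-2,3-dichloro-6-methylphenol; 11 1-[(tert-butyldimethylsilyl)oxy]propan-2-one
Product: 13 4-[1-(tert-butyldimethylsilyloxy)-2-hydroxypropan-2-yl]-2,3-dichloro-6-methylphenol (racemic carbinol), via dilithiated phenol 12 (not isolated)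
Conditions: n-BuLi (2.1 equiv), THF, −78 °C; then 11, −78 → −40 °C; NH4Cl
Reagents that add atoms: none
Why: O-deprotonation then bromine–lithium exchange (Br far faster than Cl, and −78 °C is below aryne formation) gives an aryllithium that adds 1,2 to the ketone; the carbinol centre is left racemic on purpose because it becomes the acetyl carbonyl in step 9.

**Step 7**
Reactants: 13 4-[1-(tert-butyldimethylsilyloxy)-2-hydroxypropan-2-yl]-2,3-dichloro-6-methylphenol
Product: 14 (6R)-4-[1-(tert-butyldimethylsilyloxy)-2-hydroxypropan-2-yl]-2,3-dichloro-6-hydroxy-6-methylcyclohexa-2,4-dien-1-one (both carbinol epimers)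
Conditions: (R)-2,2'-bis(iodyl)-1,1'-binaphthyl (0.55 equiv), CH2Cl2, −40 → 0 °C
Reagents that add atoms: (R)-2,2'-bis(iodyl)-1,1'-binaphthyl, O=I(=O)c1ccc2ccccc2c1-c1c(I(=O)=O)ccc2ccccc12
Why: Hydroxylative phenol dearomatisation by a λ5-iodane: the phenol binds iodine(V) and oxygen is delivered intramolecularly to the more electron-rich ortho carbon (C–CH3, not C–Cl), the C2-symmetric reagent choosing the ring face to set C6 as R (the antipodal reagent is used if the sense proves opposite), while the 2,3,4-substitution suppresses [4+2] dimerisation of the o-quinol.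

**Step 8**
Reactants: 14 (6R)-o-quinol
Product: 15 (1S,2R,6R)-6-[1-(tert-butyldimethylsilyloxy)-2-hydroxypropan-2-yl]-4,5-dichloro-2-hydroxy-2-methyl-7-oxabicyclo[4.1.0]hept-4-en-3-one (oxirane cis to the 2-OH)
Conditions: VO(acac)2 (5 mol%), t-BuOOH, CH2Cl2, 0 °C
Reagents that add atoms: tert-butyl hydroperoxide, CC(C)(C)OO
Why: Hydroxyl-directed vanadium-catalysed epoxidation: the alkene is flanked by two tertiary allylic hydroxyls, and the ring hydroxyl delivers the peroxide to its own face (the C-methyl shields the other), so the oxirane is cis to that OH and fixes C1 and C6; the dichloroalkene is inert.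

**Step 9**
Reactants: 15 (1S,2R,6R)-epoxy alcohol
Product: 16 (4R,5R,6R)-4-acetyl-4-{[(tert-butyldimethylsilyl)oxy]methyl}-2,3-dichloro-5,6-dihydroxy-6-methylcyclohex-2-en-1-one (acetyl and both OH cis)
Conditions: BF3·OEt2 (0.5 equiv), CH2Cl2, −78 → −30 °C
Reagents that add atoms: none
Why: Proposed new method: a type III semipinacol rearrangement (Lewis-acid 1,2-shift of a 2,3-epoxy alcohol) on an epoxy-o-quinol, a substrate class on which it has not been shown and in which a silyloxymethyl group must out-migrate methyl: BF3 activates the oxirane, the tertiary allylic C6–O bond ionises in preference to the secondary C1–O bond, and the C–CH2OTBS bond antiperiplanar to it shifts from the carbinol carbon to C6 with inversion while the carbinol collapses to the methyl ketone, so the migrating carbon ends trans and the new acetyl cis to the oxygen that stays on C1 (both carbinol epimers converge on one product); the oxygen-bearing primary carbon is expected to migrate ahead of methyl as the O–CH2 carbon does in the pinacol step of Prins–pinacol ring contractions, and the closest known reaction is the Suzuki–Tsuchihashi-type semipinacol rearrangement of 2,3-epoxy alcohols to β-hydroxy ketones with an α-quaternary centre.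

**Step 10**
Reactants: 16 (4R,5R,6R)-ketol; 5 (3E,5E,7S)-5,7-dimethylnona-3,5-dien-1-yne
Product: 19 (7R,8R,8aS)-8a-acetyl-5-chloro-3-[(1E,3E,5S)-3,5-dimethylhepta-1,3-dien-1-yl]-7,8-dihydroxy-7-methyl-1,7,8,8a-tetrahydro-6H-isochromen-6-one, via TBS ynenone 17 (not isolated), via hydroxy ynenone 18 (not isolated)
Conditions: PdCl2(PPh3)2 (5 mol%), CuI (10 mol%), Et3N, THF, 45 °C (degassed); then Et3N·3HF, rt
Reagents that add atoms: none
Why: Sonogashira coupling takes the β-chloride (a vinylogous acyl chloride) and leaves the α-chloride; fluoride then frees the primary alcohol, which adds 6-endo-dig to the δ-carbon of the ynenone (1,6-oxa-Michael; it is the only hydroxyl that can close a ring without a bridgehead alkene), and C-protonation gives the conjugated pyran enol ether with no stereocentre changed.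

**Compound list**
1 | (S)-2-methylbutan-1-ol | CC[C@H](C)CO | starting material
2 | (S)-2-methylbutanal | CC[C@H](C)C=O | intermediate
3 | (2E,4S)-2,4-dimethylhex-2-enal | CC[C@H](C)/C=C(C)/C=O | intermediate
4 | (3E,5E,7S)-5,7-dimethyl-1-(trimethylsilyl)nona-3,5-dien-1-yne | CC[C@H](C)/C=C(C)/C=C/C#C[Si](C)(C)C | intermediate
5 | (3E,5E,7S)-5,7-dimethylnona-3,5-dien-1-yne | CC[C@H](C)/C=C(C)/C=C/C#C | intermediate
6 | 3-chlorophenol | Oc1cccc(Cl)c1 | starting material
7 | 4-chloro-2-hydroxybenzaldehyde | O=Cc1ccc(Cl)cc1O | intermediate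
8 | 5-chloro-2-methylphenol | Cc1ccc(Cl)cc1O | intermediate
9 | 4-bromo-5-chloro-2-methylphenol | Cc1cc(Br)c(Cl)cc1O | intermediate
10 | 4-bromo-2,3-dichloro-6-methylphenol | Cc1cc(Br)c(Cl)c(Cl)c1O | intermediate
11 | 1-[(tert-butyldimethylsilyl)oxy]propan-2-one | CC(=O)CO[Si](C)(C)C(C)(C)C | starting material
12 | lithium 2,3-dichloro-4-lithio-6-methylphenolate | [Li]Oc1c(C)cc([Li])c(Cl)c1Cl | intermediate
13 | 4-[1-(tert-butyldimethylsilyloxy)-2-hydroxypropan-2-yl]-2,3-dichloro-6-methylphenol (racemic carbinol) | Cc1cc(C(C)(O)CO[Si](C)(C)C(C)(C)C)c(Cl)c(Cl)c1O | intermediate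
14 | (6R)-4-[1-(tert-butyldimethylsilyloxy)-2-hydroxypropan-2-yl]-2,3-dichloro-6-hydroxy-6-methylcyclohexa-2,4-dien-1-one (both carbinol epimers) | ClC1=C(Cl)C(=O)[C@](C)(O)C=C1C(C)(O)CO[Si](C)(C)C(C)(C)C | intermediate
15 | (1S,2R,6R)-6-[1-(tert-butyldimethylsilyloxy)-2-hydroxypropan-2-yl]-4,5-dichloro-2-hydroxy-2-methyl-7-oxabicyclo[4.1.0]hept-4-en-3-one (both carbinol epimers) | ClC1=C(Cl)C(=O)[C@](C)(O)[C@@H]2O[C@]12C(C)(O)CO[Si](C)(C)C(C)(C)C | intermediate
16 | (4R,5R,6R)-4-acetyl-4-{[(tert-butyldimethylsilyl)oxy]methyl}-2,3-dichloro-5,6-dihydroxy-6-methylcyclohex-2-en-1-one | ClC1=C(Cl)C(=O)[C@](C)(O)[C@H](O)[C@@]1(C(C)=O)CO[Si](C)(C)C(C)(C)C | intermediate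
17 | (4S,5R,6R)-4-acetyl-4-{[(tert-butyldimethylsilyl)oxy]methyl}-2-chloro-3-[(3E,5E,7S)-5,7-dimethylnona-3,5-dien-1-yn-1-yl]-5,6-dihydroxy-6-methylcyclohex-2-en-1-one | CC[C@H](C)/C=C(C)/C=C/C#CC1=C(Cl)C(=O)[C@](C)(O)[C@H](O)[C@@]1(C(C)=O)CO[Si](C)(C)C(C)(C)C | intermediate
18 | (4S,5R,6R)-4-acetyl-2-chloro-3-[(3E,5E,7S)-5,7-dimethylnona-3,5-dien-1-yn-1-yl]-5,6-dihydroxy-4-(hydroxymethyl)-6-methylcyclohex-2-en-1-one | CC[C@H](C)/C=C(C)/C=C/C#CC1=C(Cl)C(=O)[C@](C)(O)[C@H](O)[C@@]1(C(C)=O)CO | intermediate
19 | (7R,8R,8aS)-8a-acetyl-5-chloro-3-[(1E,3E,5S)-3,5-dimethylhepta-1,3-dien-1-yl]-7,8-dihydroxy-7-methyl-1,7,8,8a-tetrahydro-6H-isochromen-6-one | CC[C@H](C)/C=C(C)/C=C/C1=CC2=C(Cl)C(=O)[C@](C)(O)[C@H](O)[C@@]2(C(C)=O)CO1 | target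

**Step count**
Total: 10 steps. Longest linear sequence: 8 steps (6 → 19, steps 3–10).

**Three steps most likely to fail**

Step 9 (the proposed new step). Methyl may migrate instead of the silyloxymethyl carbon, the oxirane may open at the secondary carbon, or fluoride may be transferred from boron. The fallback sets out from 15 and uses an acyl shift, the best-established migrating group in epoxy-alcohol and epoxy-ketone rearrangements. Et3N·3HF removes the silyl group to give the epoxy triol F1. TEMPO/PhI(OAc)2 oxidises only the primary alcohol to the epoxy α-hydroxy aldehyde F2. BF3·OEt2 then makes the formyl group shift to the oxirane carbon with the same stereochemical course, giving the formyl ketol F3. NaBH(OAc)3 reduces the aldehyde, but not the ketones, to the hydroxymethyl ketol F4. F4 is coupled with 5 under the palladium/copper conditions of step 10 and comes back to the route at 18.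

Step 7. The dichlorophenol is electron-poor, so oxygen transfer may be slow, the enantioselectivity on this 2,6-disubstituted phenol is untested, and attack at the chlorine-bearing ortho carbon would give an o-quinone. The fallback sets out from 13: the achiral stabilised λ5-iodane SIBX (THF, rt) gives the racemic o-quinol F5, which is resolved by preparative HPLC on a chiral stationary phase. The (6R) enantiomer is 14, where the fallback comes back to the route.

Step 10. The β-chloride sits between a quaternary carbon and a chlorine, so oxidative addition may be slow, and the amine base could promote retro-aldol cleavage of the β-hydroxy ketone. The fallback sets out from 5: n-BuLi then Bu3SnCl gives the alkynylstannane F6. Copper-free, base-free Stille coupling of F6 with 16 (Pd2(dba)3, P(2-furyl)3, NMP, 50 °C) comes back to the route at 17. If the ring closure of 18 lags after desilylation, a π-acid (AgOTf or Ph3PAuNTf2) replaces base catalysis to reach 19.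

**Further compounds**
F1 | step 9 | (1S,2R,6R)-4,5-dichloro-6-(1,2-dihydroxypropan-2-yl)-2-hydroxy-2-methyl-7-oxabicyclo[4.1.0]hept-4-en-3-one | ClC1=C(Cl)C(=O)[C@](C)(O)[C@@H]2O[C@]12C(C)(O)CO
F2 | step 9 | epoxy α-hydroxy aldehyde (F1 with the side-chain CH2OH oxidised to CHO) | ClC1=C(Cl)C(=O)[C@](C)(O)[C@@H]2O[C@]12C(C)(O)C=O
F3 | step 9 | formyl ketol (16 with CHO in place of CH2OTBS; acetyl and both OH cis) | ClC1=C(Cl)C(=O)[C@](C)(O)[C@H](O)[C@@]1(C(C)=O)C=O
F4 | step 9 | (4R,5R,6R)-4-acetyl-2,3-dichloro-5,6-dihydroxy-4-(hydroxymethyl)-6-methylcyclohex-2-en-1-one | ClC1=C(Cl)C(=O)[C@](C)(O)[C@H](O)[C@@]1(C(C)=O)CO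
F5 | step 7 | racemic (6RS) form of 14 | ClC1=C(Cl)C(=O)C(C)(O)C=C1C(C)(O)CO[Si](C)(C)C(C)(C)C
F6 | step 10 | tributyl[(3E,5E,7S)-5,7-dimethylnona-3,5-dien-1-yn-1-yl]stannane | CC[C@H](C)/C=C(C)/C=C/C#C[Sn](CCCC)(CCCC)CCCC
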